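The route rests on disconnecting the C1–C10 bond, which is at once the C–C bond of the 1,10-oxirane and a bond of the ten-membered carbocycle. An intramolecular Corey–Chaykovsky reaction forms it: a diphenylsulfonium ylide at C1 adds to a C10 methyl ketone and the alkoxide expels Ph2S, so one operation closes the cyclodecane and builds the trisubstituted trans-epoxide from the latent carbonyl (C10) and ylide (C1) carbons. The precursor is an acyclic keto sulfonium salt on a trans-γ-butyrolactone (C6, C7 from an Evans aldol; C8 from allylboration) with the E-C4=C5 olefin. Peripheral epoxidation, α-methylenation and tigloylation finish the synthesis.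

Key step: step 12

Remark: germacrane numbering is used for all intermediates (ring C1–C10, lactone C6–O–C12(=O)–C11, methylene C13, methyls C14 on C10 and C15 on C4); the target is read as the (1R,4R,5R,6S,7R,8R,10R) isomer carrying an (E)-2-methylbut-2-enoate (tiglate).

Step 1
Reactants: 1 5-chloropent-1-yne
Product: 2 (2E)-6-chloro-3-methylhex-2-en-1-ol
Conditions: AlMe3, Cp2ZrCl2 (cat.), CH2Cl2, 0 °C to rt; then (CH2O)n, THF, 0 °C to rt
Reagents that add atoms: trimethylaluminium C[Al](C)C; paraformaldehyde (formaldehyde unit) C=O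
Why: Negishi carboalumination (zirconium-catalysed syn addition of Me–Al to the terminal alkyne with methyl on the internal carbon) followed by hydroxymethylation of the alkenylalane with retention fixes the E trisubstituted olefin C4=C5 with C15 cis to C6.

Step 2
Reactants: 2 (2E)-6-chloro-3-methylhex-2-en-1-ol
Product: 3 (2E)-6-chloro-3-methylhex-2-enal
Conditions: MnO2, CH2Cl2, rt
Reagents that add atoms: none
Why: MnO2 oxidises only the allylic alcohol and leaves the E geometry and the alkyl chloride untouched (allylic oxidation).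

Step 3
Reactants: 4 (4S)-4-benzyl-1,3-oxazolidin-2-one; 5 methyl 4-chloro-4-oxobutanoate
Product: 6 methyl 4-[(4S)-4-benzyl-2-oxo-1,3-oxazolidin-3-yl]-4-oxobutanoate
Conditions: n-BuLi, THF, −78 °C; then 5, −78 to 0 °C
Reagents that add atoms: none
Why: N-Acylation of the lithiated oxazolidinone by the acid chloride is faster than attack at the methyl ester and gives the imide needed for the auxiliary-controlled aldol reaction.

Step 4
Reactants: 6 succinate imide; 3 (2E)-6-chloro-3-methylhex-2-enal
Product: 8 trans-lactone imide (2R,3S), via syn-aldol hydroxy ester 7 (not isolated)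
Conditions: Bu2BOTf, iPr2NEt, CH2Cl2, −78 to 0 °C; H2O2, pH 7 buffer, MeOH, 0 °C; then PPTS (cat.), CH2Cl2, rt
Reagents that add atoms: none
Why: Evans syn-aldol reaction in which the Z boron enolate formed at C7 (boron chelated by the imide, ester not enolised) adds to the enal through a chair transition state on the face away from the benzyl group, which sets C6 and C7 (6R,7S in this intermediate, the 6α-O/7α-H pattern of the target), after which the C6 hydroxyl lactonises onto the C12 methyl ester to the trans γ-lactone.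

Step 5
Reactants: 8 trans-lactone imide
Product: 9 S-ethyl thioester of the lactone C8 acid
Conditions: EtSH, n-BuLi, THF, −78 to 0 °C
Reagents that add atoms: ethanethiol CCS
Why: Thiolate acyl substitution at the exocyclic imide carbonyl (auxiliary displacement) is fast at low temperature, while the weakly basic thiolate neither epimerises C7 nor eliminates the β-acyloxy group and any opening of the lactone is reversible.

Step 6
Reactants: 9 S-ethyl thioester
Product: 10 lactone C8 aldehyde
Conditions: Et3SiH, Pd/C (cat.), acetone, rt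
Reagents that add atoms: none
Why: Fukuyama reduction, in which palladium inserts into the C–S bond and Et3SiH delivers hydride, stops at the aldehyde under neutral conditions that spare the lactone, the chloride and the trisubstituted olefin.

Step 7
Reactants: 10 lactone C8 aldehyde
Product: 11 (8R)-homoallylic alcohol
Conditions: (+)-B-allyldiisopinocampheylborane, Et2O, −78 °C; then H2O2, pH 7 buffer, MeOH, 0 °C
Reagents that add atoms: (+)-B-allyldiisopinocampheylborane C=CCB([C@H]1C[C@H]2C[C@@H]([C@@H]1C)C2(C)C)[C@H]1C[C@H]2C[C@@H]([C@@H]1C)C2(C)C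
Why: Brown allylboration through a closed chair transition state under reagent control of the isopinocampheyl groups (borane from (−)-α-pinene) sets C8 as 8R (8β-O) at −78 °C, where the β-acyloxy aldehyde neither epimerises nor eliminates.

Step 8
Reactants: 11 (8R)-homoallylic alcohol
Product: 12 C8 tert-butyldimethylsilyl ether
Conditions: TBSOTf, 2,6-lutidine, CH2Cl2, −78 to 0 °C
Reagents that add atoms: tert-butyldimethylsilyl trifluoromethanesulfonate CC(C)(C)[Si](C)(C)OS(=O)(=O)C(F)(F)F
Why: Silylation of the secondary alcohol prevents translactonisation to the 8,12-lactone and turns the C8 oxygen into a poor leaving group for the base-mediated ring closure.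

Step 9
Reactants: 12 C8 silyl ether with terminal vinyl group
Product: 13 C10 methyl ketone (chloride)
Conditions: PdCl2 (cat.), CuCl, O2 (1 atm), DMF/H2O, rt
Reagents that add atoms: water O
Why: Tsuji–Wacker oxidation (Markovnikov hydroxypalladation of the monosubstituted olefin by divalent palladium, then β-hydride elimination) gives the C10 methyl ketone, while the trisubstituted C4=C5 olefin does not react.

Step 10
Reactants: 13 chloro ketone
Product: 14 iodo ketone
Conditions: NaI, acetone, reflux
Reagents that add atoms: sodium iodide [Na+].[I-]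
Why: Finkelstein SN2 exchange, driven by precipitation of NaCl from acetone, gives the iodide required for silver-assisted alkylation of sulfur.

Step 11
Reactants: 14 iodo ketone
Product: 15 C1 diphenylsulfonium trifluoromethanesulfonate
Conditions: Ph2S, AgOSO2CF3, CH2Cl2, rt, dark
Reagents that add atoms: diphenyl sulfide c1ccc(Sc2ccccc2)cc1; silver trifluoromethanesulfonate [Ag+].[O-]S(=O)(=O)C(F)(F)F
Why: Silver-assisted S-alkylation of diphenyl sulfide by the primary iodide gives an alkyldiphenylsulfonium salt whose only acidic α-hydrogens are at C1.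

Step 12
Reactants: 15 C1 diphenylsulfonium trifluoromethanesulfonate
Product: 18 8β-silyloxy-1β,10α-epoxy-13-norgermacr-4(E)-en-12,6α-olide, via sulfonium ylide 16 (not isolated), via betaine 17 (not isolated)
Conditions: KN(SiMe3)2 (slow addition), THF, −78 to −20 °C, 1–2 mM
Reagents that add atoms: none
Why: Proposed new method: KN(SiMe3)2 removes an α-hydrogen at C1, the only acidic C–H of the sulfonium group, the non-stabilised ylide 16 adds through C1 to the C10 ketone to give betaine 17, and the C10 alkoxide displaces Ph2S from C1 with inversion. The closest known reaction type is the Corey–Chaykovsky epoxidation of ketones with alkyldiphenylsulfonium ylides, established intermolecularly and for closure of common-sized rings, so that its use for a ten-membered carbocycle is the untested element. The carbocycle closes by 10-exo-trig addition to the carbonyl group and the oxirane by 3-exo-tet substitution. C1 and C10 are set together in the irreversible addition step, where the trans-lactone and the E-C4=C5 olefin should hold the chain in the crown-like germacrolide fold with C14 and C15 on the same face, which places C2 and C9 trans on the oxirane and gives the 1β,10α (1R,10R) isomer. The step needs ylide formation in preference to enolisation, to β-elimination of the C8 silyl ether and to attack at the lactone, which the much higher acidity of the sulfonium α-C–H, the poor silanolate leaving group and the higher electrophilicity of the ketone should secure, and ring closure in preference to oligomerisation, which slow addition of base at high dilution should secure.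

Step 13
Reactants: 18 1,10-epoxy-4-ene macrocycle
Product: 19 8β-silyloxy-1β,10α:4α,5β-diepoxy-13-norgermacran-12,6α-olide
Conditions: mCPBA, NaHCO3, CH2Cl2, 0 °C
Reagents that add atoms: 3-chloroperoxybenzoic acid OOC(=O)c1cccc(Cl)c1
Why: Prilezhaev epoxidation of the only olefin takes place from the exposed outer face of the ten-membered ring in its crown-like germacrolide conformation and should give the 4α,5β (4R,5R) trans-epoxide, the facial preference established for germacrolide 4,5-olefins.

Step 14
Reactants: 19 diepoxy lactone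
Product: 22 α-methylene lactone (C8 silyl ether), via Mannich base 20 (not isolated), via trimethylammonium iodide 21 (not isolated)
Conditions: LiN(iPr)2, THF, −78 °C; CH2=NMe2+ I−, −78 °C to rt; then MeI, MeOH, rt; then NaHCO3 (aq), EtOAc, rt
Reagents that add atoms: Eschenmoser's salt (N,N-dimethylmethyleneiminium iodide) C=[N+](C)C.[I-]
Why: Mannich reaction of the lithium enolate (C11 is the only enolisable position) with Eschenmoser's salt, quaternisation with MeI and E1cB elimination of trimethylamine install the C11=C13 methylene without touching the epoxides.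

Step 15
Reactants: 22 α-methylene lactone (C8 silyl ether)
Product: 23 8β-hydroxy-1β,10α:4α,5β-diepoxygermacr-11(13)-en-12,6α-olide
Conditions: Bu4NF, AcOH, THF, 0 °C to rt
Reagents that add atoms: none
Why: Fluoride-mediated desilylation buffered with acetic acid frees the 8β-hydroxyl while the buffer suppresses translactonisation and conjugate addition to the α-methylene lactone.

Step 16
Reactants: 23 8β-hydroxy diepoxide
Product: 24 target (CNP0311437.1)
Conditions: tigloyl chloride, Et3N, DMAP (cat.), CH2Cl2, 0 °C to rt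
Reagents that add atoms: tigloyl chloride [(2E)-2-methylbut-2-enoyl chloride] C/C=C(\C)C(Cl)=O
Why: DMAP-catalysed acylation (nucleophilic catalysis through the acylpyridinium ion) esterifies the 8β-hydroxyl with retention at C8 and keeps the E geometry of the tiglate.

Compound list
1 | 5-chloropent-1-yne | C#CCCCCl | starting material
2 | (2E)-6-chloro-3-methylhex-2-en-1-ol | OC/C=C(\C)CCCCl | intermediate
3 | (2E)-6-chloro-3-methylhex-2-enal | O=C/C=C(\C)CCCCl | intermediate
4 | (4S)-4-benzyl-1,3-oxazolidin-2-one | O=C1OC[C@H](Cc2ccccc2)N1 | starting material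
5 | methyl 4-chloro-4-oxobutanoate | COC(=O)CCC(Cl)=O | starting material
6 | methyl 4-[(4S)-4-benzyl-2-oxo-1,3-oxazolidin-3-yl]-4-oxobutanoate | COC(=O)CCC(=O)N1[C@@H](Cc2ccccc2)COC1=O | intermediate
7 | methyl (3S,4R,5E)-3-{[(4S)-4-benzyl-2-oxo-1,3-oxazolidin-3-yl]carbonyl}-9-chloro-4-hydroxy-6-methylnon-5-enoate (syn-aldol hydroxy ester) | COC(=O)C[C@H](C(=O)N1[C@@H](Cc2ccccc2)COC1=O)[C@H](O)/C=C(\C)CCCCl | intermediate (not isolated)
8 | (4S)-4-benzyl-3-{[(2R,3S)-2-[(1E)-5-chloro-2-methylpent-1-en-1-yl]-5-oxooxolan-3-yl]carbonyl}-1,3-oxazolidin-2-one (trans-lactone imide) | O=C1C[C@H](C(=O)N2[C@@H](Cc3ccccc3)COC2=O)[C@@H](/C=C(\C)CCCCl)O1 | intermediate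
9 | S-ethyl (2R,3S)-2-[(1E)-5-chloro-2-methylpent-1-en-1-yl]-5-oxooxolane-3-carbothioate | O=C1C[C@H](C(=O)SCC)[C@@H](/C=C(\C)CCCCl)O1 | intermediate
10 | (2R,3S)-2-[(1E)-5-chloro-2-methylpent-1-en-1-yl]-5-oxooxolane-3-carbaldehyde | O=C1C[C@H](C=O)[C@@H](/C=C(\C)CCCCl)O1 | intermediate
11 | (4R,5R)-5-[(1E)-5-chloro-2-methylpent-1-en-1-yl]-4-[(1R)-1-hydroxybut-3-en-1-yl]oxolan-2-one | O=C1C[C@H]([C@H](O)CC=C)[C@@H](/C=C(\C)CCCCl)O1 | intermediate
12 | (4S,5R)-4-[(1R)-1-[(tert-butyldimethylsilyl)oxy]but-3-en-1-yl]-5-[(1E)-5-chloro-2-methylpent-1-en-1-yl]oxolan-2-one | O=C1C[C@H]([C@H](O[Si](C)(C)C(C)(C)C)CC=C)[C@@H](/C=C(\C)CCCCl)O1 | intermediate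
13 | (4S,5R)-4-[(1R)-1-[(tert-butyldimethylsilyl)oxy]-3-oxobutyl]-5-[(1E)-5-chloro-2-methylpent-1-en-1-yl]oxolan-2-one | O=C1C[C@H]([C@H](O[Si](C)(C)C(C)(C)C)CC(C)=O)[C@@H](/C=C(\C)CCCCl)O1 | intermediate
14 | (4S,5R)-4-[(1R)-1-[(tert-butyldimethylsilyl)oxy]-3-oxobutyl]-5-[(1E)-5-iodo-2-methylpent-1-en-1-yl]oxolan-2-one | O=C1C[C@H]([C@H](O[Si](C)(C)C(C)(C)C)CC(C)=O)[C@@H](/C=C(\C)CCCI)O1 | intermediate
15 | {(4E)-5-[(2R,3S)-3-[(1R)-1-[(tert-butyldimethylsilyl)oxy]-3-oxobutyl]-5-oxooxolan-2-yl]-4-methylpent-4-en-1-yl}diphenylsulfonium trifluoromethanesulfonate | O=C1C[C@H]([C@H](O[Si](C)(C)C(C)(C)C)CC(C)=O)[C@@H](/C=C(\C)CCC[S+](c2ccccc2)c2ccccc2)O1.[O-]S(=O)(=O)C(F)(F)F | intermediate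
16 | sulfonium ylide of 15 (carbanion at C1 next to diphenylsulfonium) | O=C1C[C@H]([C@H](O[Si](C)(C)C(C)(C)C)CC(C)=O)[C@@H](/C=C(\C)CC[CH-][S+](c2ccccc2)c2ccccc2)O1 | intermediate (not isolated)
17 | betaine: ten-membered ring closed at C1–C10, C10 alkoxide (10α-O) and C1 diphenylsulfonium anti to it, 8β-silyloxy, 4E-ene, 12,6α-lactone | O=C1O[C@@H]2/C=C(\C)CC[C@H]([S+](c3ccccc3)c3ccccc3)[C@@]([O-])(C)C[C@@H](O[Si](C)(C)C(C)(C)C)[C@H]2C1 | intermediate (not isolated)
18 | 8β-[(tert-butyldimethylsilyl)oxy]-1β,10α-epoxy-13-norgermacr-4(E)-en-12,6α-olide (1R,6R,7S,8R,10R) | O=C1O[C@@H]2/C=C(\C)CC[C@H]3O[C@]3(C)C[C@@H](O[Si](C)(C)C(C)(C)C)[C@H]2C1 | intermediate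
19 | 8β-[(tert-butyldimethylsilyl)oxy]-1β,10α:4α,5β-diepoxy-13-norgermacran-12,6α-olide (1R,4R,5R,6S,7S,8R,10R) | O=C1O[C@@H]2[C@H]3O[C@]3(C)CC[C@H]4O[C@]4(C)C[C@@H](O[Si](C)(C)C(C)(C)C)[C@H]2C1 | intermediate
20 | Mannich base: 19 carrying CH2NMe2 at C11 (C11 epimers) | O=C1O[C@@H]2[C@H]3O[C@]3(C)CC[C@H]4O[C@]4(C)C[C@@H](O[Si](C)(C)C(C)(C)C)[C@H]2C1CN(C)C | intermediate (not isolated)
21 | trimethylammonium iodide of 20 (CH2NMe3+ at C11) | O=C1O[C@@H]2[C@H]3O[C@]3(C)CC[C@H]4O[C@]4(C)C[C@@H](O[Si](C)(C)C(C)(C)C)[C@H]2C1C[N+](C)(C)C.[I-] | intermediate (not isolated)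
22 | 8β-[(tert-butyldimethylsilyl)oxy]-1β,10α:4α,5β-diepoxygermacr-11(13)-en-12,6α-olide (1R,4R,5R,6S,7S,8R,10R) | O=C1O[C@@H]2[C@H]3O[C@]3(C)CC[C@H]4O[C@]4(C)C[C@@H](O[Si](C)(C)C(C)(C)C)[C@H]2C1=C | intermediate
23 | 8β-hydroxy-1β,10α:4α,5β-diepoxygermacr-11(13)-en-12,6α-olide (1R,4R,5R,6S,7R,8R,10R) | O=C1O[C@@H]2[C@H]3O[C@]3(C)CC[C@H]4O[C@]4(C)C[C@@H](O)[C@H]2C1=C | intermediate
24 | 1β,10α:4α,5β-diepoxy-8β-[(E)-2-methylbut-2-enoyloxy]germacr-11(13)-en-12,6α-olide (1R,4R,5R,6S,7R,8R,10R), CNP0311437.1 | C=C1C(=O)O[C@H]2[C@H]1[C@H](OC(=O)/C(C)=C/C)C[C@@]1(C)O[C@@H]1CC[C@@]1(C)O[C@H]21 | target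

Total step count: 16. Longest linear sequence: 15 steps (1 to 24 through steps 1, 2 and 4–16; step 3 prepares the imide 6 in a side branch).

Steps most likely to fail

Step 12 (Proposed new method). The risk is that the non-stabilised ylide decays (proton transfer from the ketone α-positions, loss of Ph2S) or oligomerises faster than the strained ten-membered ring closes, or that addition takes the course leading to the cis-oxirane.

Step 6. The risk is loss of the aldehyde by β-elimination of the lactone carboxylate, or palladium-mediated cleavage of the allylic C6–O bond and over-reduction by the silane. The fallback avoids palladium and the thioester: it sets out from imide 8, whose auxiliary is removed reductively with NaBH4 in THF/H2O at 0 °C to give the primary alcohol (4R,5R)-5-[(1E)-5-chloro-2-methylpent-1-en-1-yl]-4-(hydroxymethyl)oxolan-2-one F1, and oxidation with Dess–Martin periodinane (NaHCO3, CH2Cl2) returns to the route at aldehyde 10.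

Step 13. The risk is poor facial selectivity if the 13-nor, 8-silyloxy macrocycle populates a second ring conformer. The fallback sets the epoxide under catalyst control before ring closure and sets out from chloro ketone 13. Shi epoxidation (D-fructose-derived ketone catalyst, KHSO5, K2CO3 buffer, MeCN/dimethoxymethane/H2O, 0 °C) gives the (4R,5R)-epoxide, (4S,5S)-4-[(1R)-1-[(tert-butyldimethylsilyl)oxy]-3-oxobutyl]-5-[(2R,3R)-3-(3-chloropropyl)-3-methyloxiran-2-yl]oxolan-2-one F2. Finkelstein exchange (NaI, acetone) gives the iodide F3, and Ph2S with AgOSO2CF3 gives the epoxy sulfonium trifluoromethanesulfonate F4. Ring closure under the conditions of step 12 returns to the route at diepoxide 19.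

Further compounds
F1 | step 6 | (4R,5R)-5-[(1E)-5-chloro-2-methylpent-1-en-1-yl]-4-(hydroxymethyl)oxolan-2-one | O=C1C[C@H](CO)[C@@H](/C=C(\C)CCCCl)O1
F2 | step 13 | (4S,5S)-4-[(1R)-1-[(tert-butyldimethylsilyl)oxy]-3-oxobutyl]-5-[(2R,3R)-3-(3-chloropropyl)-3-methyloxiran-2-yl]oxolan-2-one | O=C1C[C@H]([C@H](O[Si](C)(C)C(C)(C)C)CC(C)=O)[C@@H]([C@H]2O[C@]2(C)CCCCl)O1
F3 | step 13 | (4S,5S)-4-[(1R)-1-[(tert-butyldimethylsilyl)oxy]-3-oxobutyl]-5-[(2R,3R)-3-(3-iodopropyl)-3-methyloxiran-2-yl]oxolan-2-one | O=C1C[C@H]([C@H](O[Si](C)(C)C(C)(C)C)CC(C)=O)[C@@H]([C@H]2O[C@]2(C)CCCI)O1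
F4 | step 13 | {3-[(2R,3R)-3-[(2S,3S)-3-[(1R)-1-[(tert-butyldimethylsilyl)oxy]-3-oxobutyl]-5-oxooxolan-2-yl]-2-methyloxiran-2-yl]propyl}diphenylsulfonium trifluoromethanesulfonate | O=C1C[C@H]([C@H](O[Si](C)(C)C(C)(C)C)CC(C)=O)[C@@H]([C@H]2O[C@]2(C)CCC[S+](c3ccccc3)c3ccccc3)O1.[O-]S(=O)(=O)C(F)(F)F
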